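**Plan**
- Retrosynthesis: the O–benzyl bond on ring B is cut first (protecting group). The C3–C4 bond of ring C (CH2 to ketone carbon) is cut next, which opens ring C to the achiral aldehyde 10. Then follow the formyl C–C bond on ring A, the C=CH2 of the enol ether (back to an ester C=O), and the ester C–O bond between the ring-A phenol and the ring-B acid.
- Forward: acid chloride 3 (ring B) and bromophenol 5 (ring A) are joined as an aryl ester. The ester C=O is methylenated to a 1-arylvinyl aryl ether, the bromide is exchanged for a formyl group, ring C is closed by hydroacylation, and the benzyl group is removed last.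
- Enabling feature: the ketone carbon C4 sits on ring A ortho to O1, C2 carries both O1 and ring B, and C3 is a plain CH2. A formyl C–H at C4 and a C2=C3 enol ether (1,1-disubstituted, no allylic hydrogen) are therefore the hydroacylation retron of ring C, reached from an ester by adding one carbon.
- Stereochemistry: the only stereocenter, C2 (S), is created in the ring closure from an achiral precursor under control of the chiral bisphosphine on rhodium. The one later step is neutral, so C2 should not epimerise.

Key step: step 7

Assumption: DTBM-SEGPHOS is used as the ligand enantiomer that gives the 2S product; the sense of induction on this new substrate class cannot be fixed in advance and would be established in a trial run.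

**Route**

Step 1
Reactants: 1 3-hydroxy-4,5-dimethoxybenzoic acid
Product: 2 3-(benzyloxy)-4,5-dimethoxybenzoic acid
Conditions: BnBr (1.2 equiv), KOH (3 equiv), EtOH/H2O, reflux; then aq. HCl to pH 2
Reagents that add atoms: benzyl bromide, BrCc1ccccc1
Why: Williamson ether synthesis in which the phenoxide is far more nucleophilic than the carboxylate in aqueous ethanol, and any benzyl ester that forms is saponified by the excess hydroxide before acidification.

Step 2
Reactants: 2 3-(benzyloxy)-4,5-dimethoxybenzoic acid
Product: 3 3-(benzyloxy)-4,5-dimethoxybenzoyl chloride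
Conditions: (COCl)2 (1.5 equiv), DMF (cat.), CH2Cl2, 0 °C to rt; evaporation, crude used directly
Reagents that add atoms: oxalyl chloride, O=C(Cl)C(=O)Cl
Why: Acid chloride formation through the chloroiminium (Vilsmeier-type) species from DMF and oxalyl chloride, under conditions to which the aryl methyl and benzyl ethers are inert.

Step 3
Reactants: 4 2,3-dimethoxyphenol
Product: 5 6-bromo-2,3-dimethoxyphenol
Conditions: Br2 (1.0 equiv), t-BuNH2 (2.0 equiv), toluene/CH2Cl2, −78 °C to rt
Reagents that add atoms: bromine, BrBr
Why: Amine-directed ortho-bromination of a phenol, in which N-bromo-tert-butylamine formed in the flask delivers bromine through a hydrogen-bonded phenol complex, so the only free ortho position (C6) should be substituted in preference to the para position.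

Step 4
Reactants: 3 3-(benzyloxy)-4,5-dimethoxybenzoyl chloride; 5 6-bromo-2,3-dimethoxyphenol
Product: 6 6-bromo-2,3-dimethoxyphenyl 3-(benzyloxy)-4,5-dimethoxybenzoate
Conditions: Et3N (1.5 equiv), DMAP (0.1 equiv), CH2Cl2, 0 °C to rt
Reagents that add atoms: none
Why: DMAP-catalysed acyl transfer (Steglich-type acylation via the N-acylpyridinium ion) should overcome the hindrance of the di-ortho-substituted phenol.

Step 5
Reactants: 6 6-bromo-2,3-dimethoxyphenyl 3-(benzyloxy)-4,5-dimethoxybenzoate
Product: 7 1-(benzyloxy)-5-[1-(6-bromo-2,3-dimethoxyphenoxy)ethenyl]-2,3-dimethoxybenzene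
Conditions: Cp2TiMe2 (3 equiv), toluene, 70 °C, dark; hexane, filtration through basic Al2O3
Reagents that add atoms: dimethyltitanocene Cp2TiMe2, C[Ti](C)(C1C=CC=C1)C1C=CC=C1
Why: Petasis methylenation, in which Cp2TiMe2 loses methane to Cp2Ti=CH2, which adds [2+2] to the ester carbonyl and cycloreverts to the enol ether; aryl benzoates are established substrates and the aryl bromide and ethers are inert to this non-basic reagent.

Step 6
Reactants: 7 1-(benzyloxy)-5-[1-(6-bromo-2,3-dimethoxyphenoxy)ethenyl]-2,3-dimethoxybenzene
Product: 10 2-({1-[3-(benzyloxy)-4,5-dimethoxyphenyl]ethenyl}oxy)-3,4-dimethoxybenzaldehyde, via aryllithium 8 (not isolated), via lithium hemiaminal alkoxide 9 (not isolated)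
Conditions: n-BuLi (1.05 equiv), THF, −78 °C; DMF (3 equiv), −78 to 0 °C; H2O quench; chromatography on Et3N-deactivated SiO2
Reagents that add atoms: N,N-dimethylformamide, CN(C)C=O; n-butyllithium, [Li]CCCC (supplies the lithium of 8 and 9 only)
Why: Bromine–lithium exchange at −78 °C is faster than addition of n-BuLi to the enol ether or benzylic deprotonation, and Bouveault formylation gives a tetrahedral adduct that releases the aldehyde only on neutral aqueous work-up, so the acid-labile enol ether (prone to hydrolysis and to Prins-type attack on an activated carbonyl) never meets acid.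

Step 7
Reactants: 10 2-({1-[3-(benzyloxy)-4,5-dimethoxyphenyl]ethenyl}oxy)-3,4-dimethoxybenzaldehyde
Product: 11 (2S)-2-[3-(benzyloxy)-4,5-dimethoxyphenyl]-7,8-dimethoxy-2,3-dihydro-4H-chromen-4-one
Conditions: [Rh(cod)Cl]2 (2.5 mol %), DTBM-SEGPHOS (5 mol %, enantiomer chosen for the 2S configuration), NaB[3,5-(CF3)2C6H3]4 (5 mol %), degassed 1,4-dioxane, 60–80 °C
Reagents that add atoms: none
Why: Proposed new method: a cationic bisphosphine complex of monovalent rhodium should insert into the formyl C–H bond of 10 to give an acyl hydride of trivalent rhodium, bind the enol-ether C=CH2, deliver the hydride to the carbon that carries O1 and ring B (the future C2) so that rhodium sits on the terminal CH2 (the future C3), and then form the C3–C4 bond by reductive elimination from the seven-membered acyl alkyl rhodacycle. The closest known reaction type is the rhodium/bisphosphine-catalysed enantioselective intramolecular hydroacylation of ortho-allylbenzaldehydes with 1,1-disubstituted alkenes to 3-substituted tetralones; replacing the benzylic CH2 of that tether by an ether oxygen, which makes the alkene an enol ether, is the untested element. Ring C is closed in a 6-endo-trig mode, the acyl carbon bonding to the terminal alkene carbon. The new stereocenter C2 is controlled only by the chiral bisphosphine, which selects one enantioface of the prochiral alkene in the hydride-insertion and reductive-elimination sequence, the substrate being achiral. The step needs endo over exo regioselectivity, hydroacylation over decarbonylation and an alkene that stays in place: the exo path would require a rhodium–carbon bond and reductive elimination at a carbon already bearing aryl, aryloxy and methyl groups (leading to a 2-aryl-2-methylbenzofuran-3-one), and the C=CH2 unit has no allylic hydrogen, so isomerisation by chain walking is impossible. The neutral, aprotic conditions should leave the new C2 center untouched, since it epimerises only through acid- or base-induced retro-oxa-Michael opening.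

Step 8
Reactants: 11 (2S)-2-[3-(benzyloxy)-4,5-dimethoxyphenyl]-7,8-dimethoxy-2,3-dihydro-4H-chromen-4-one
Product: 12 (2S)-2-(3-hydroxy-4,5-dimethoxyphenyl)-7,8-dimethoxy-2,3-dihydro-4H-chromen-4-one
Conditions: H2 (1 atm), Pd/C (10 wt %), EtOAc, rt
Reagents that add atoms: none
Why: Hydrogenolysis of the aryl benzyl ether is neutral, so C2 should keep its configuration; the cyclic benzylic C2–O1 bond and the aryl ketone react much more slowly, and the reaction would be stopped when 11 is consumed.

**Compound list**

1 | 3-hydroxy-4,5-dimethoxybenzoic acid | COc1cc(C(=O)O)cc(O)c1OC | starting material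
2 | 3-(benzyloxy)-4,5-dimethoxybenzoic acid | COc1cc(C(=O)O)cc(OCc2ccccc2)c1OC | intermediate
3 | 3-(benzyloxy)-4,5-dimethoxybenzoyl chloride | COc1cc(C(=O)Cl)cc(OCc2ccccc2)c1OC | intermediate
4 | 2,3-dimethoxyphenol | COc1cccc(O)c1OC | starting material
5 | 6-bromo-2,3-dimethoxyphenol | COc1ccc(Br)c(O)c1OC | intermediate
6 | 6-bromo-2,3-dimethoxyphenyl 3-(benzyloxy)-4,5-dimethoxybenzoate | COc1ccc(Br)c(OC(=O)c2cc(OC)c(OC)c(OCc3ccccc3)c2)c1OC | intermediate
7 | 1-(benzyloxy)-5-[1-(6-bromo-2,3-dimethoxyphenoxy)ethenyl]-2,3-dimethoxybenzene | COc1ccc(Br)c(OC(=C)c2cc(OC)c(OC)c(OCc3ccccc3)c2)c1OC | intermediate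
8 | [2-({1-[3-(benzyloxy)-4,5-dimethoxyphenyl]ethenyl}oxy)-3,4-dimethoxyphenyl]lithium (formed in the flask, not isolated) | [Li]c1ccc(OC)c(OC)c1OC(=C)c1cc(OC)c(OC)c(OCc2ccccc2)c1 | intermediate
9 | lithium [2-({1-[3-(benzyloxy)-4,5-dimethoxyphenyl]ethenyl}oxy)-3,4-dimethoxyphenyl](dimethylamino)methanolate (formed in the flask, not isolated) | [Li]OC(N(C)C)c1ccc(OC)c(OC)c1OC(=C)c1cc(OC)c(OC)c(OCc2ccccc2)c1 | intermediate
10 | 2-({1-[3-(benzyloxy)-4,5-dimethoxyphenyl]ethenyl}oxy)-3,4-dimethoxybenzaldehyde | COc1ccc(C=O)c(OC(=C)c2cc(OC)c(OC)c(OCc3ccccc3)c2)c1OC | intermediate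
11 | (2S)-2-[3-(benzyloxy)-4,5-dimethoxyphenyl]-7,8-dimethoxy-2,3-dihydro-4H-chromen-4-one | COc1cc([C@@H]2CC(=O)c3ccc(OC)c(OC)c3O2)cc(OCc2ccccc2)c1OC | intermediate
12 | (2S)-2-(3-hydroxy-4,5-dimethoxyphenyl)-7,8-dimethoxy-2,3-dihydro-4H-chromen-4-one | COc1cc([C@@H]2CC(=O)c3ccc(OC)c(OC)c3O2)cc(O)c1OC | target

**Step count**

Total steps: 8. Longest linear sequence: 7 steps (steps 1, 2, 4, 5, 6, 7 and 8, from 1 to 12).

**Steps most likely to fail**

1. Step 7 (proposed new method). What may go wrong:
   - decarbonylation of the acyl rhodium hydride may outrun alkene insertion and tie the catalyst up as a carbonyl complex;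
   - the alkyl rhodium intermediate may undergo β-aryloxy elimination;
   - the cationic metal may act as a Lewis acid and trigger Prins-type attack of the enol ether on the aldehyde;
   - enantioface discrimination may be poor.

   The fallback uses known chemistry, sets out from acid chloride 3 and returns at 11. Reduction of 3 with LiAlH(Ot-Bu)3 (THF, −78 °C) should give 3-(benzyloxy)-4,5-dimethoxybenzaldehyde F1. Claisen–Schmidt condensation of it with commercial 1-(2-hydroxy-3,4-dimethoxyphenyl)ethan-1-one (KOH, EtOH, rt) should give (E)-3-[3-(benzyloxy)-4,5-dimethoxyphenyl]-1-(2-hydroxy-3,4-dimethoxyphenyl)prop-2-en-1-one F2. Oxa-Michael ring closure (NaOAc, EtOH, reflux) should give racemic 2-[3-(benzyloxy)-4,5-dimethoxyphenyl]-7,8-dimethoxy-2,3-dihydro-4H-chromen-4-one F3. Kinetic resolution by asymmetric transfer hydrogenation (RhCl(Cp*)[TsDPEN], HCO2H/Et3N, EtOAc, with the catalyst enantiomer that reduces the 2R ketone faster) should convert the 2R enantiomer into (2R,4R)-2-[3-(benzyloxy)-4,5-dimethoxyphenyl]-7,8-dimethoxy-3,4-dihydro-2H-chromen-4-ol F4 and leave 11, which is separated by chromatography.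

2. Step 5. What may go wrong: incomplete methylenation of the hindered aryl ester, or hydrolysis of the enol ether during isolation.

   The fallback builds the enol ether by C–O coupling instead of carbonyl methylenation; it sets out from acid chloride 3 and returns at 10. Me2CuLi (THF, −78 °C) should give 1-[3-(benzyloxy)-4,5-dimethoxyphenyl]ethan-1-one F5. Treatment with (PhO)3P/Br2/Et3N (CH2Cl2, −60 °C to reflux) should give 1-(benzyloxy)-5-(1-bromoethenyl)-2,3-dimethoxybenzene F6. Ullmann-type O-vinylation of commercial 2-hydroxy-3,4-dimethoxybenzaldehyde with F6 (CuCl cat., 2,2,6,6-tetramethylheptane-3,5-dione, Cs2CO3, NMP, 100 °C) should give 10 directly.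

3. Step 3. What may go wrong: poor regioselectivity, with bromination para to the hydroxyl group or double bromination.

   The fallback fixes the position by directed ortho-metalation; it sets out from 4 and returns at 5. MOMCl/i-Pr2NEt (CH2Cl2) should give 1,2-dimethoxy-3-(methoxymethoxy)benzene F7. n-BuLi (THF, 0 °C) should lithiate next to the stronger directing OMOM group to give [3,4-dimethoxy-2-(methoxymethoxy)phenyl]lithium F8. Quenching with BrCCl2CCl2Br should give 1-bromo-3,4-dimethoxy-2-(methoxymethoxy)benzene F9. HCl in MeOH should then release 5.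

**Further compounds**

F1 | step 7 | 3-(benzyloxy)-4,5-dimethoxybenzaldehyde | COc1cc(C=O)cc(OCc2ccccc2)c1OC
F2 | step 7 | (E)-3-[3-(benzyloxy)-4,5-dimethoxyphenyl]-1-(2-hydroxy-3,4-dimethoxyphenyl)prop-2-en-1-one | COc1ccc(C(=O)/C=C/c2cc(OC)c(OC)c(OCc3ccccc3)c2)c(O)c1OC
F3 | step 7 | racemic 2-[3-(benzyloxy)-4,5-dimethoxyphenyl]-7,8-dimethoxy-2,3-dihydro-4H-chromen-4-one | COc1cc(C2CC(=O)c3ccc(OC)c(OC)c3O2)cc(OCc2ccccc2)c1OC
F4 | step 7 | (2R,4R)-2-[3-(benzyloxy)-4,5-dimethoxyphenyl]-7,8-dimethoxy-3,4-dihydro-2H-chromen-4-ol | COc1cc([C@H]2C[C@@H](O)c3ccc(OC)c(OC)c3O2)cc(OCc2ccccc2)c1OC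
F5 | step 5 | 1-[3-(benzyloxy)-4,5-dimethoxyphenyl]ethan-1-one | COc1cc(C(C)=O)cc(OCc2ccccc2)c1OC
F6 | step 5 | 1-(benzyloxy)-5-(1-bromoethenyl)-2,3-dimethoxybenzene | COc1cc(C(Br)=C)cc(OCc2ccccc2)c1OC
F7 | step 3 | 1,2-dimethoxy-3-(methoxymethoxy)benzene | COCOc1cccc(OC)c1OC
F8 | step 3 | [3,4-dimethoxy-2-(methoxymethoxy)phenyl]lithium | COCOc1c([Li])ccc(OC)c1OC
F9 | step 3 | 1-bromo-3,4-dimethoxy-2-(methoxymethoxy)benzene | COCOc1c(Br)ccc(OC)c1OC
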